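## Retrosynthetic overview

- The target is read as a bicyclo[3.2.1]oct-3-ene-2,8-dione. Its six-membered ring (C1, C2, C3, C4, C5, C8) is the dearomatised resorcinol ring of one resveratrol unit, bridged across C1 and C5 by the alkene carbons C7 and C6 of a second unit.
- The enabling feature: the C8 ketone spans a five-carbon unit C1–C5 that corresponds to a quinone-derived pentadienyl cation, and C7 (next to C1, which lies between two carbonyls) carries the para-oxygenated aryl that stabilises a benzylic cation. C5–C6 and C1–C7 are therefore cut together (formal [5+2], the bond set of the presumed biosynthesis) to 2-methoxy-6-styryl-1,4-benzoquinone and a cis-resveratrol tris(silyl ether).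
- The quinone oxidation level (one extra oxygen, at C3) stops the ring from aromatising between the two bond formations; it is removed afterwards through the enol triflate (Pd(OAc)2/HCO2H).
- Ring order: the six-membered ring comes from an arene (2-bromo-6-methoxyphenol; Heck reaction, then oxidation to the quinone); the cyclopentanone ring is closed last, in the cycloaddition, which sets all four stereocentres under TiCl2(TADDOLate).
- End game: triflation, reduction, global desilylation.

Key step: step 5

Assumption: the route is written for the enantiomer of the TADDOLate complex that exposes the quinone face leading to the (5S) bridgehead, and the endo preference of aryl alkenes in this cycloaddition is taken to hold for the cis-stilbene.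

Abbreviations: TBS = tert-butyldimethylsilyl; TADDOL = trans-2,2-dimethyl-α,α,α′,α′-tetraphenyl-1,3-dioxolane-4,5-dimethanol.

## Route

Step 1
Reactants: 1 2-bromo-6-methoxyphenol; 2 tert-butyldimethyl(4-vinylphenoxy)silane
Product: 3 2-methoxy-6-[(E)-2-(4-TBSO-phenyl)ethenyl]phenol
Conditions: Pd(OAc)2 (5 mol %), P(o-tol)3 (10 mol %), Et3N, MeCN, 85 °C
Reagents that add atoms: none
Why: Mizoroki–Heck reaction: oxidative addition of the aryl bromide to zerovalent palladium, syn-insertion of the styrene and syn-β-hydride elimination should give the (E)-stilbene, while the weak amine base in MeCN leaves the phenol un-ionised so that the aryl silyl ether is not transferred.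

Step 2
Reactants: 3 2-methoxy-6-[(E)-2-(4-TBSO-phenyl)ethenyl]phenol
Product: 4 2-methoxy-6-[(E)-2-(4-TBSO-phenyl)ethenyl]-1,4-benzoquinone
Conditions: (KO3S)2NO (2.5 equiv), KH2PO4, acetone/H2O, 20 °C
Reagents that add atoms: Fremy's salt (KO3S)2NO, [K+].[K+].[O]N(S(=O)(=O)[O-])S(=O)(=O)[O-]
Why: Teuber oxidation: the phenoxyl radical is trapped at the free para position by a second equivalent of the nitroxyl radical and collapses to the para-quinone, and the near-neutral buffer should spare the aryl silyl ether and the (E)-alkene.

Step 3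
Reactants: 5 (E)-resveratrol
Product: 6 (E)-3,5,4′-tris(TBSO)stilbene
Conditions: TBSCl, imidazole, DMF, 20 °C
Reagents that add atoms: tert-butyldimethylsilyl chloride (TBSCl), CC(C)(C)[Si](C)(C)Cl
Why: Standard silylation of phenols with a silyl chloride and imidazole, which should protect all three hydroxyl groups and keep the alkene electron-rich without touching its geometry.

Step 4
Reactants: 6 (E)-3,5,4′-tris(TBSO)stilbene
Product: 7 (Z)-3,5,4′-tris(TBSO)stilbene
Conditions: benzil (10 mol %), 405 nm LED, degassed MeCN, 20 °C
Reagents that add atoms: none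
Why: Triplet-sensitised E-to-Z photoisomerisation of a stilbene: energy transfer from benzil is faster to the trans isomer, so the photostationary mixture should be rich in the cis-alkene, which is wanted because step 5 has to place both aryl groups on the same face.

Step 5
Reactants: 4 2-methoxy-6-[(E)-2-(4-TBSO-phenyl)ethenyl]-1,4-benzoquinone; 7 (Z)-3,5,4′-tris(TBSO)stilbene
Product: 9 (1S,5S,6R,7R)-6-[3,5-bis(TBSO)phenyl]-3-hydroxy-7-(4-TBSO-phenyl)-4-[(E)-2-(4-TBSO-phenyl)ethenyl]bicyclo[3.2.1]oct-3-ene-2,8-dione (6-aryl endo, 7-aryl exo), via 7-epi cycloadduct 8 (not isolated)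
Conditions: TiCl2(TADDOLate) (3 equiv; from TiCl4, Ti(OiPr)4 and whichever enantiomer of TADDOL delivers the (5S)-cycloadduct), CH2Cl2, −78 °C then −45 °C; aq. NaHCO3
Reagents that add atoms: none
Why: Tetravalent titanium chelated between the C1 carbonyl and the C2 methoxy oxygen of 4 makes quinone C5 a Michael acceptor; the alkene carbon of 7 that bears the 3,5-disiloxyphenyl ring (the one β to the 4-siloxyphenyl donor) adds there, the 4-siloxybenzyl cation so formed is captured by quinone C3 (the β-carbon of the vinylogous ester) before the ring can lose a proton and aromatise, and chloride takes the methyl group off the oxocarbenium ion, which leaves the C2 ketone and the titanium enolate of the diosphenol at the former quinone C1. This is the stepwise formal [5+2] cycloaddition of a 2-alkoxyquinone–titanium pentadienyl cation with an aryl alkene, a known route to 7-aryl-3-hydroxybicyclo[3.2.1]oct-3-ene-2,8-diones that has also been run with TADDOL-derived titanium complexes. The five-membered ring closes in the second bond formation as a 5-(enolexo)-exo-trig attack of the enol-ether carbon on the benzylic cation, the six-membered ring being already in place. C5 and C6 are set in the first bond formation, in which the cis-alkene should add with both aryl groups over the quinone π-surface (the endo preference of aryl alkenes in this reaction; the trans-alkene would put only the 4-siloxyphenyl group endo and lead to the 6-exo series), so that the 3,5-disiloxyphenyl group ends endo; C1 is dictated by the bridge; C7 ends with its aryl exo, trans to the C6 aryl, because the benzylic cation can rotate before closure and the crowded all-endo epimer 8 re-ionises at C1–C7 under the Lewis acid at −45 °C; the absolute configuration comes from the TADDOLate ligand, which blocks one face of the chelated quinone. The step needs attack at C5 by the right alkene carbon and C-closure at C3 in place of closure at oxygen or at C6: the chelate and the 4-siloxy donor fix the regiochemistry, and the low temperature, the aprotic medium and the styryl group on C6 (closure there would build a quaternary centre) favour C3.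

Step 6
Reactants: 9 (1S,5S,6R,7R)-3-hydroxy cycloadduct
Product: 10 (1S,5S,6R,7R)-6-[3,5-bis(TBSO)phenyl]-2,8-dioxo-7-(4-TBSO-phenyl)-4-[(E)-2-(4-TBSO-phenyl)ethenyl]bicyclo[3.2.1]oct-3-en-3-yl trifluoromethanesulfonate
Conditions: PhNTf2, Et3N, DMAP (10 mol %), CH2Cl2, 0 to 20 °C
Reagents that add atoms: N-phenylbis(trifluoromethanesulfonimide) (PhNTf2), O=S(=O)(N(c1ccccc1)S(=O)(=O)C(F)(F)F)C(F)(F)F
Why: O-Sulfonylation of the acidic diosphenol (enolised 1,2-diketone) with a mild triflating agent; neither ketone can form another enolate because C1 and C5 are bridgeheads, and the aryl silyl ethers are inert.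

Step 7
Reactants: 10 enol triflate
Product: 11 (1R,5S,6R,7R)-6-[3,5-bis(TBSO)phenyl]-7-(4-TBSO-phenyl)-4-[(E)-2-(4-TBSO-phenyl)ethenyl]bicyclo[3.2.1]oct-3-ene-2,8-dione
Conditions: Pd(OAc)2 (5 mol %), PPh3 (10 mol %), HCO2H, Bu3N, DMF, 60 °C
Reagents that add atoms: none
Why: Palladium-catalysed formate reduction of an enol triflate: oxidative addition of the C3–O bond to zerovalent palladium, exchange of triflate for formate, loss of CO2 and reductive elimination of C3–H, with no change at the four stereocentres.

Step 8
Reactants: 11 tetrakis-TBS ether of the target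
Product: 12 (1R,5S,6R,7R)-6-(3,5-dihydroxyphenyl)-7-(4-hydroxyphenyl)-4-[(E)-2-(4-hydroxyphenyl)ethenyl]bicyclo[3.2.1]oct-3-ene-2,8-dione
Conditions: HF·pyridine, pyridine, THF, 0 to 20 °C
Reagents that add atoms: none
Why: Fluoride-mediated cleavage of the four aryl silyl ethers under buffered, weakly acidic conditions, chosen so that no phenoxide forms that could open the C1–C7 bond by a retro-Michael reaction; the bridgehead stereocentres cannot epimerise by enolisation.

## Compound list

1 | 2-bromo-6-methoxyphenol | COc1cccc(Br)c1O | starting material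
2 | tert-butyldimethyl(4-vinylphenoxy)silane | C=Cc1ccc(O[Si](C)(C)C(C)(C)C)cc1 | starting material
3 | 2-methoxy-6-[(E)-2-(4-TBSO-phenyl)ethenyl]phenol | COc1cccc(/C=C/c2ccc(O[Si](C)(C)C(C)(C)C)cc2)c1O | intermediate
4 | 2-methoxy-6-[(E)-2-(4-TBSO-phenyl)ethenyl]-1,4-benzoquinone | COC1=CC(=O)C=C(/C=C/c2ccc(O[Si](C)(C)C(C)(C)C)cc2)C1=O | intermediate
5 | (E)-resveratrol | Oc1ccc(/C=C/c2cc(O)cc(O)c2)cc1 | starting material
6 | (E)-3,5,4′-tris(TBSO)stilbene | CC(C)(C)[Si](C)(C)Oc1ccc(/C=C/c2cc(O[Si](C)(C)C(C)(C)C)cc(O[Si](C)(C)C(C)(C)C)c2)cc1 | intermediate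
7 | (Z)-3,5,4′-tris(TBSO)stilbene | CC(C)(C)[Si](C)(C)Oc1ccc(/C=C\c2cc(O[Si](C)(C)C(C)(C)C)cc(O[Si](C)(C)C(C)(C)C)c2)cc1 | intermediate
8 | 7-epi cycloadduct, (1S,5S,6R,7S), both aryl groups endo (formed in the flask as its titanium enolate) | O=C1C(O)=C(/C=C/c2ccc(O[Si](C)(C)C(C)(C)C)cc2)[C@H]2C(=O)[C@@H]1[C@@H](c1ccc(O[Si](C)(C)C(C)(C)C)cc1)[C@H]2c1cc(O[Si](C)(C)C(C)(C)C)cc(O[Si](C)(C)C(C)(C)C)c1 | intermediate
9 | (1S,5S,6R,7R)-6-[3,5-bis(TBSO)phenyl]-3-hydroxy-7-(4-TBSO-phenyl)-4-[(E)-2-(4-TBSO-phenyl)ethenyl]bicyclo[3.2.1]oct-3-ene-2,8-dione | O=C1C(O)=C(/C=C/c2ccc(O[Si](C)(C)C(C)(C)C)cc2)[C@H]2C(=O)[C@@H]1[C@H](c1ccc(O[Si](C)(C)C(C)(C)C)cc1)[C@H]2c1cc(O[Si](C)(C)C(C)(C)C)cc(O[Si](C)(C)C(C)(C)C)c1 | intermediate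
10 | (1S,5S,6R,7R)-enol triflate of 9 at C3 | O=C1C(OS(=O)(=O)C(F)(F)F)=C(/C=C/c2ccc(O[Si](C)(C)C(C)(C)C)cc2)[C@H]2C(=O)[C@@H]1[C@H](c1ccc(O[Si](C)(C)C(C)(C)C)cc1)[C@H]2c1cc(O[Si](C)(C)C(C)(C)C)cc(O[Si](C)(C)C(C)(C)C)c1 | intermediate
11 | (1R,5S,6R,7R)-tetrakis-TBS ether of the target | O=C1C=C(/C=C/c2ccc(O[Si](C)(C)C(C)(C)C)cc2)[C@H]2C(=O)[C@@H]1[C@H](c1ccc(O[Si](C)(C)C(C)(C)C)cc1)[C@H]2c1cc(O[Si](C)(C)C(C)(C)C)cc(O[Si](C)(C)C(C)(C)C)c1 | intermediate
12 | (1R,5S,6R,7R)-6-(3,5-dihydroxyphenyl)-7-(4-hydroxyphenyl)-4-[(E)-2-(4-hydroxyphenyl)ethenyl]bicyclo[3.2.1]oct-3-ene-2,8-dione | O=C1C=C(/C=C/c2ccc(O)cc2)[C@H]2C(=O)[C@@H]1[C@H](c1ccc(O)cc1)[C@H]2c1cc(O)cc(O)c1 | target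

## Step count and risks

Total step count: 8. Longest linear sequence: 6 steps (1 → 3 → 4 → 9 → 10 → 11 → 12, or 5 → 6 → 7 → 9 → 10 → 11 → 12).

Steps most likely to fail:

1. Step 5 (key step). What may go wrong: the bulky, less Lewis-acidic TiCl2(TADDOLate) may discriminate the two faces of the chelated quinone poorly and close the C1–C7 bond slowly, so that the ion pair leaks through the C8 oxygen to the aromatised dihydrobenzofuran, or the cis-alkene equilibrates with its trans isomer before it adds. Fallback: stereocontrol is taken out of the cycloaddition. Setting out from 4 and 7, the reaction is run with TiCl4 alone (CH2Cl2, −78 °C), the smallest and strongest promoter of this reaction type, under which addition and C-closure should be fastest. This gives 9 as a racemate, that is together with its mirror image, ent-cycloadduct F1. The two are separated by preparative chromatography on a chiral stationary phase (cellulose tris(3,5-dimethylphenylcarbamate)), and the route is rejoined at 9.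

2. Step 2. What may go wrong: the phenoxyl radical of 3 is delocalised into the ortho-styryl arm, so radical coupling at the vinyl carbon can compete with oxygenation at the para position. Fallback: the order is reversed, so that the ring is oxidised before the arm is attached. Setting out from 1, the same oxidation ((KO3S)2NO, KH2PO4, acetone/H2O) of the simple phenol gives 2-bromo-6-methoxy-1,4-benzoquinone F2. Setting out from 2, cross-metathesis with vinylboronic acid pinacol ester (second-generation Grubbs catalyst RuCl2(=CHPh)(PCy3)(H2IMes), CH2Cl2, 40 °C) gives the (E)-alkenylboronate F3. Suzuki–Miyaura coupling of F2 with F3 (Pd(PPh3)4, CsF, dioxane, 60 °C) comes back to the route at 4.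

3. Step 4. What may go wrong: an incomplete photostationary state, co-elution of the non-polar E and Z silyl ethers, and slow photocyclisation of the cis isomer on long irradiation. Fallback: the geometry is set before protection. Setting out from 5, irradiation (365 nm, EtOH, 20 °C) gives cis-resveratrol F4, which as a free triol should be separable from the trans isomer by crystallisation of the latter and reversed-phase chromatography. Silylation (TBSCl, imidazole, DMF) then comes back to the route at 7.

Further compounds

F1 | step 5 | ent-cycloadduct, (1R,5R,6S,7S), mirror image of 9 | O=C1C(O)=C(/C=C/c2ccc(O[Si](C)(C)C(C)(C)C)cc2)[C@@H]2C(=O)[C@H]1[C@@H](c1ccc(O[Si](C)(C)C(C)(C)C)cc1)[C@@H]2c1cc(O[Si](C)(C)C(C)(C)C)cc(O[Si](C)(C)C(C)(C)C)c1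
F2 | step 2 | 2-bromo-6-methoxy-1,4-benzoquinone | COC1=CC(=O)C=C(Br)C1=O
F3 | step 2 | 2-[(E)-2-(4-TBSO-phenyl)ethenyl]-4,4,5,5-tetramethyl-1,3,2-dioxaborolane | CC(C)(C)[Si](C)(C)Oc1ccc(/C=C/B2OC(C)(C)C(C)(C)O2)cc1
F4 | step 4 | cis-resveratrol | Oc1ccc(/C=C\c2cc(O)cc(O)c2)cc1
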